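Assumption: the (S,S)-allylsilane 5 is taken to deliver allyl to the face of ketone 4 that gives (R)-6. If the sense is the reverse, the equally available (R,R)-silane is used and nothing else changes.

Numbering: azulene numbering is used for all bicyclic compounds. C1 carries the O-angeloyl group, C3 the OH and i-Pr, C3a an H, C4 the O-aroyl group, C6 a Me and C8a a Me. β is the face of the C8a methyl.

## Retrosynthetic overview

1. Remove the 4-hydroxybenzoate (installed last) and the angelate. The 4α-carbinol comes from an OH-directed ketone reduction, and the C6=C7 alkene from 1,4-hydrogenation of a ring diene.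
2. The 3-hydroxy-4-oxo-5,7-diene comes from fluoride unmasking of a silylene-bridged 8a-methylazulenone, which is a cycloheptatriene silyl enol ether.
3. Key step: an intramolecular Buchner reaction of an α-diazo ethyl ketone hung on the benzylic carbinol carbon forms C8a–C3a and C8a–C8. The cyclopentanone and the seven-membered ring arise together, through a norcaradiene.
4. The diazoketone comes from the acid and diazoethane. The acid comes from a homoallylic tertiary carbinol, made by phenol-directed asymmetric allylation of 2-hydroxy-4-methylisobutyrophenone, which comes from m-cresol and isobutyryl chloride.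
5. Ring order: the purchased benzene ring, then a temporary dioxasiline ring, then the five- and seven-membered rings in one operation, then removal of the dioxasiline.

## Route

**Step 1**
Reactants: 1 m-cresol; 2 isobutyryl chloride
Product: 4 1-(2-hydroxy-4-methylphenyl)-2-methylpropan-1-one, via m-tolyl isobutyrate 3 (not isolated)
Conditions: neat, 60 °C, 1 h; then AlCl3 (1.5 equiv), 130 °C, 2 h; ice/aq. HCl
Reagents that add atoms: isobutyryl chloride (2), CC(C)C(=O)Cl
Why: O-acylation followed by a thermodynamically controlled Fries rearrangement, which at high temperature gives the aluminium-chelated ortho-hydroxy ketone at the less hindered ortho position (para to the methyl); no stereocentre is formed.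

**Step 2**
Reactants: 4 1-(2-hydroxy-4-methylphenyl)-2-methylpropan-1-one; 5 (3aS,7aS)-2-allyl-1,3-bis(4-bromobenzyl)-2-chlorooctahydro-1H-1,3,2-benzodiazasilole
Product: 6 (R)-2-(3-hydroxy-2-methylhex-5-en-3-yl)-5-methylphenol
Conditions: 5 (1.5 equiv), CH2Cl2, 40 °C, 24 h; 1 M HCl, then aq. NaHCO3 (diamine recovered)
Reagents that add atoms: allylsilane 5, C=CC[Si]1(Cl)N(Cc2ccc(Br)cc2)[C@H]2CCCC[C@@H]2N1Cc1ccc(Br)cc1
Why: Phenol-directed asymmetric allylation with a strained chiral allylchlorosilane (Leighton-type allylation), in which the phenol displaces chloride, the ketone chelates to the acidified silicon and allyl is transferred through a closed chair transition state to one carbonyl face, a process known to accept hindered 2-hydroxyaryl isopropyl ketones, and this sets C3 as R.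

**Step 3**
Reactants: 6 (R)-2-(3-hydroxy-2-methylhex-5-en-3-yl)-5-methylphenol
Product: 7 (R)-4-allyl-2,2-di-tert-butyl-4-isopropyl-7-methyl-4H-1,3,2-benzodioxasiline
Conditions: tBu2Si(OTf)2 (1.2 equiv), 2,6-lutidine (3 equiv), CH2Cl2, 0 °C to reflux
Reagents that add atoms: di-tert-butylsilyl bis(trifluoromethanesulfonate), CC(C)(C)[Si](OS(=O)(=O)C(F)(F)F)(OS(=O)(=O)C(F)(F)F)C(C)(C)C
Why: Cyclic silylene formation (fast phenol silylation, then intramolecular capture of the tertiary alcohol) masks both hydroxyls with one reagent, locks the C3–O bond beside the aryl oxygen and leaves both oxygens too hindered and too weakly basic to trap a carbenoid; C3 is untouched.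

**Step 4**
Reactants: 7 (R)-4-allyl-2,2-di-tert-butyl-4-isopropyl-7-methyl-4H-1,3,2-benzodioxasiline
Product: 9 (R)-2-(2,2-di-tert-butyl-4-isopropyl-7-methyl-4H-1,3,2-benzodioxasilin-4-yl)acetic acid, via aldehyde 8 (not isolated)
Conditions: O3, CH2Cl2–MeOH, −78 °C; Me2S, to rt; concentrate; NaClO2, NaH2PO4, 2-methyl-2-butene, t-BuOH–H2O, 0 °C to rt
Reagents that add atoms: ozone, [O-][O+]=O; sodium chlorite, [Na+].[O-]Cl=O
Why: Ozonolysis of the only alkene with reductive work-up and Pinnick oxidation of the crude aldehyde, with the alkene scavenger keeping HOCl away from the electron-rich arene; C3 is fully substituted and cannot epimerise.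

**Step 5**
Reactants: 10 N-ethyl-N-nitrosourea
Product: 11 diazoethane (dried ethereal solution, used at once)
Conditions: 40% aq. KOH, Et2O, 0 °C; ether layer decanted, dried over KOH pellets
Reagents that add atoms: none
Why: Base-induced fragmentation of an N-alkyl-N-nitrosourea, the standard generation of a diazoalkane.

**Step 6**
Reactants: 9 (R)-2-(2,2-di-tert-butyl-4-isopropyl-7-methyl-4H-1,3,2-benzodioxasilin-4-yl)acetic acid; 11 diazoethane
Product: 13 (R)-3-diazo-1-(2,2-di-tert-butyl-4-isopropyl-7-methyl-4H-1,3,2-benzodioxasilin-4-yl)butan-2-one, via acid chloride 12 (not isolated)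
Conditions: (COCl)2, N,N-dimethylformamide (cat.), CH2Cl2, 0 °C to rt, evaporate; then 11 (3 equiv), Et2O, −20 to 0 °C
Reagents that add atoms: diazoethane (11), CC=[N+]=[N-]; oxalyl chloride, O=C(Cl)C(=O)Cl (chlorine of 12 only)
Why: Acylation of a diazoalkane by an acid chloride (Arndt–Eistert-type first stage), with a second equivalent of diazoethane consuming the HCl so that the diazoketone survives; no stereocentre is touched.

**Step 7 (key step)**
Reactants: 13 (R)-3-diazo-1-(2,2-di-tert-butyl-4-isopropyl-7-methyl-4H-1,3,2-benzodioxasilin-4-yl)butan-2-one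
Product: 15 (3R,8aR)-3,4-[(di-tert-butylsilanediyl)bis(oxy)]-3-isopropyl-6,8a-dimethyl-3,8a-dihydroazulen-1(2H)-one, via norcaradiene 14 (not isolated)
Conditions: Rh2(O2CC3F7)4 (1 mol %), CH2Cl2, 40 °C, 13 added over 4 h (final 0.01 M); filtration through basic alumina
Reagents that add atoms: none
Why: Intramolecular Buchner reaction (arene cyclopropanation by an electrophilic divalent-rhodium carbenoid, then 6π opening of norcaradiene 14), in which perfluorobutyrate ligands favour aromatic cycloaddition over C–H insertion and the silylene ring places the CH2 arm and the isopropyl group on opposite faces of the arene, so the carbenoid reaches only the unsubstituted C3a–C8 bond from its own face, closing the cyclopentanone and the seven-membered ring together and setting the C8a methyl cis to the C3 oxygen and trans to isopropyl (8aR).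

**Step 8**
Reactants: 15 (3R,8aR)-3,4-[(di-tert-butylsilanediyl)bis(oxy)]-3-isopropyl-6,8a-dimethyl-3,8a-dihydroazulen-1(2H)-one
Product: 16 (1R,3R,8aR)-3,4-[(di-tert-butylsilanediyl)bis(oxy)]-3-isopropyl-6,8a-dimethyl-1,2,3,8a-tetrahydroazulen-1-ol (1β-OH)
Conditions: (3aS)-1-methyl-3,3-diphenyltetrahydro-3H-pyrrolo[1,2-c][1,3,2]oxazaborole (0.3 equiv), catecholborane (2 equiv), toluene, −78 to −40 °C; MeOH, aq. NaHCO3
Reagents that add atoms: none
Why: Corey–Bakshi–Shibata reduction, in which the catalyst distinguishes the quaternary C8a side (large) from the C2 methylene side (small) as in 2,2-disubstituted cyclopentanones and delivers hydride to the α-face to give 1R (OH cis to the C8a methyl), while catecholborane at low temperature leaves the triene and the silyl enol ether alone.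

**Step 9**
Reactants: 16 (1R,3R,8aR)-azulenol from step 8; 17 angelic acid, (Z)-2-methylbut-2-enoic acid
Product: 18 (1R,3R,8aR)-3,4-[(di-tert-butylsilanediyl)bis(oxy)]-3-isopropyl-6,8a-dimethyl-1,2,3,8a-tetrahydroazulen-1-yl (Z)-2-methylbut-2-enoate
Conditions: 17, 2,4,6-trichlorobenzoyl chloride, Et3N, toluene, rt, 2 h; then 16, 80 °C (no 4-(dimethylamino)pyridine)
Reagents that add atoms: angelic acid (17), C/C=C(/C)C(=O)O
Why: Yamaguchi mixed-anhydride esterification run without a nucleophilic catalyst, the usual way to angeloylate hindered secondary alcohols without Z-to-E isomerisation; C1–OH is the only free hydroxyl and no stereocentre is touched.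

**Step 10**
Reactants: 18 silylene-bridged angelate from step 9
Product: 20 (1R,3R,3aR,8aR)-3-hydroxy-3-isopropyl-6,8a-dimethyl-4-oxo-1,2,3,3a,4,8a-hexahydroazulen-1-yl (Z)-2-methylbut-2-enoate (H-3a α and trans-fused), via trienol 19 (not isolated)
Conditions: HF·pyridine, pyridine–THF, 0 °C to rt; aq. NaHCO3
Reagents that add atoms: none
Why: Fluoride cleavage of the silylene frees trienol 19, which ketonises by protonation at C3a, and because C3a stays enolisable it settles in the thermodynamically preferred trans-fused form in which the C3a–C4 bond is trans to the isopropyl group and the 3β-OH hydrogen-bonds to the ketone.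

**Step 11**
Reactants: 20 hydroxy dienone angelate from step 10
Product: 21 (1R,3R,3aS,4S,8aR)-3,4-dihydroxy-3-isopropyl-6,8a-dimethyl-1,2,3,3a,4,8a-hexahydroazulen-1-yl (Z)-2-methylbut-2-enoate (4α-OH)
Conditions: Me4NBH(OAc)3 (5 equiv), MeCN–AcOH 1:1, −30 to −20 °C
Reagents that add atoms: none
Why: Evans–Saksena hydroxyl-directed reduction, in which the borohydride is bound by the β-oriented C3–OH and hydride is delivered internally to the β-face of the C4 ketone in a 1,2 sense, giving the 1,3-anti 4α-alcohol (4S) against the external-attack bias of the axial C8a methyl; the ester is inert.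

**Step 12**
Reactants: 21 dienediol angelate from step 11
Product: 22 (1R,3R,3aS,4S,8aR)-3,4-dihydroxy-3-isopropyl-6,8a-dimethyl-1,2,3,3a,4,5,8,8a-octahydroazulen-1-yl (Z)-2-methylbut-2-enoate
Conditions: Cr(CO)3(η6-C10H8) (15 mol %), H2 (5 MPa), acetone, 40 °C
Reagents that add atoms: none
Why: Catalytic 1,4-hydrogenation of an s-cis 1,3-diene by a zerovalent chromium tricarbonyl fragment, which binds only the ring diene in η4 fashion and adds hydrogen to its termini C5 and C8 to leave the C6=C7 alkene (as in sorbate to 3-hexenoate), while isolated alkenes and the angelate enoate are not substrates and no stereocentre is made.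

**Step 13**
Reactants: 22 diol angelate from step 12; 23 4-acetoxybenzoyl chloride
Product: 25 target (1R,3R,3aS,4S,8aR)-3-hydroxy-4-(4-hydroxybenzoyloxy)-3-isopropyl-6,8a-dimethyl-1,2,3,3a,4,5,8,8a-octahydroazulen-1-yl (Z)-2-methylbut-2-enoate, via acetoxybenzoate 24 (not isolated)
Conditions: 23 (1.5 equiv), Et3N, 4-(dimethylamino)pyridine (cat.), CH2Cl2, 0 °C to rt; then pyrrolidine (5 equiv), rt, 1 h
Reagents that add atoms: 4-acetoxybenzoyl chloride (23), CC(=O)Oc1ccc(cc1)C(=O)Cl
Why: Nucleophile-catalysed acylation of the only secondary hydroxyl (the tertiary C3–OH is inert) followed in the same flask by chemoselective aminolysis of the much more electrophilic aryl acetate, which leaves the alkyl benzoate and the angelate intact; no stereocentre is touched.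

## Compound list

1 | m-cresol | Cc1cccc(O)c1 | starting material
2 | isobutyryl chloride | CC(C)C(=O)Cl | starting material
3 | m-tolyl isobutyrate | CC(C)C(=O)Oc1cccc(C)c1 | intermediate
4 | 1-(2-hydroxy-4-methylphenyl)-2-methylpropan-1-one | CC(C)C(=O)c1ccc(C)cc1O | intermediate
5 | (3aS,7aS)-2-allyl-1,3-bis(4-bromobenzyl)-2-chlorooctahydro-1H-1,3,2-benzodiazasilole | C=CC[Si]1(Cl)N(Cc2ccc(Br)cc2)[C@H]2CCCC[C@@H]2N1Cc1ccc(Br)cc1 | starting material
6 | (R)-2-(3-hydroxy-2-methylhex-5-en-3-yl)-5-methylphenol | C=CC[C@@](O)(C(C)C)c1ccc(C)cc1O | intermediate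
7 | (R)-4-allyl-2,2-di-tert-butyl-4-isopropyl-7-methyl-4H-1,3,2-benzodioxasiline | C=CC[C@@](O2)(C(C)C)c1ccc(C)cc1O[Si]2(C(C)(C)C)C(C)(C)C | intermediate
8 | (R)-2-(2,2-di-tert-butyl-4-isopropyl-7-methyl-4H-1,3,2-benzodioxasilin-4-yl)acetaldehyde | O=CC[C@@](O2)(C(C)C)c1ccc(C)cc1O[Si]2(C(C)(C)C)C(C)(C)C | intermediate
9 | (R)-2-(2,2-di-tert-butyl-4-isopropyl-7-methyl-4H-1,3,2-benzodioxasilin-4-yl)acetic acid | OC(=O)C[C@@](O2)(C(C)C)c1ccc(C)cc1O[Si]2(C(C)(C)C)C(C)(C)C | intermediate
10 | N-ethyl-N-nitrosourea | CCN(N=O)C(N)=O | starting material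
11 | diazoethane | CC=[N+]=[N-] | intermediate
12 | acid chloride of 9 | ClC(=O)C[C@@](O2)(C(C)C)c1ccc(C)cc1O[Si]2(C(C)(C)C)C(C)(C)C | intermediate
13 | (R)-3-diazo-1-(2,2-di-tert-butyl-4-isopropyl-7-methyl-4H-1,3,2-benzodioxasilin-4-yl)butan-2-one | CC(=[N+]=[N-])C(=O)C[C@@](O2)(C(C)C)c1ccc(C)cc1O[Si]2(C(C)(C)C)C(C)(C)C | intermediate
14 | norcaradiene valence isomer of 15 (cyclopropane C3a–C8–C8a on the face of the CH2 arm) | O=C1C[C@@](O3)(C(C)C)[C@@]24C(O[Si]3(C(C)(C)C)C(C)(C)C)=CC(C)=C[C@@H]2[C@]41C | intermediate
15 | (3R,8aR)-3,4-[(di-tert-butylsilanediyl)bis(oxy)]-3-isopropyl-6,8a-dimethyl-3,8a-dihydroazulen-1(2H)-one | O=C1C[C@@](O3)(C(C)C)C2=C(O[Si]3(C(C)(C)C)C(C)(C)C)C=C(C)C=C[C@]21C | intermediate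
16 | (1R,3R,8aR)-1β-alcohol of 15 | O[C@@H]1C[C@@](O3)(C(C)C)C2=C(O[Si]3(C(C)(C)C)C(C)(C)C)C=C(C)C=C[C@]21C | intermediate
17 | angelic acid | C/C=C(/C)C(=O)O | starting material
18 | angelate of 16 | C/C=C(/C)C(=O)O[C@@H]1C[C@@](O3)(C(C)C)C2=C(O[Si]3(C(C)(C)C)C(C)(C)C)C=C(C)C=C[C@]21C | intermediate
19 | (1R,3R,8aR)-3,4-dihydroxy trienol angelate | C/C=C(/C)C(=O)O[C@@H]1C[C@@](O)(C(C)C)C2=C(O)C=C(C)C=C[C@]21C | intermediate
20 | (1R,3R,3aR,8aR)-3-hydroxy-4-oxo-5,7-diene angelate | C/C=C(/C)C(=O)O[C@@H]1C[C@@](O)(C(C)C)[C@@H]2C(=O)C=C(C)C=C[C@]21C | intermediate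
21 | (1R,3R,3aS,4S,8aR)-3,4-dihydroxy-5,7-diene angelate | C/C=C(/C)C(=O)O[C@@H]1C[C@@](O)(C(C)C)[C@@H]2[C@@H](O)C=C(C)C=C[C@]21C | intermediate
22 | (1R,3R,3aS,4S,8aR)-3,4-dihydroxy-6-ene angelate | C/C=C(/C)C(=O)O[C@@H]1C[C@@](O)(C(C)C)[C@@H]2[C@@H](O)CC(C)=CC[C@]21C | intermediate
23 | 4-acetoxybenzoyl chloride | CC(=O)Oc1ccc(cc1)C(=O)Cl | starting material
24 | 4-O-(4-acetoxybenzoyl) derivative of 22 | C/C=C(/C)C(=O)O[C@@H]1C[C@@](O)(C(C)C)[C@@H]2[C@@H](OC(=O)c3ccc(OC(C)=O)cc3)CC(C)=CC[C@]21C | intermediate
25 | CNP0188626.1 | C/C=C(/C)C(=O)O[C@@H]1C[C@@](O)(C(C)C)[C@@H]2[C@@H](OC(=O)c3ccc(O)cc3)CC(C)=CC[C@]21C | target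

## Step count and risks

Total step count: 13, made up of 12 steps on the main line plus the generation of diazoethane.
Longest linear sequence: 12 steps (1–4 and 6–13, from m-cresol).

**Step 7, the Buchner reaction.** The methyl-bearing carbenoid may be lost to a 1,2-hydride shift or to insertion into the isopropyl C–H, or it may add too slowly to the crowded arene. In that case the quaternary centre is no longer made in the cycloaddition.
- The fallback sets out from acid chloride 12, which is treated with ethereal diazomethane to give the terminal diazoketone F1.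
- The carbenoid from F1 is unhindered and has no β-hydrogen. It undergoes the best-precedented form of the same ring-forming event with Rh2(O2CC3F7)4 and gives the 8a-H azulenone F2.
- The potassium enolate of F2 (KN(SiMe3)2, THF, −78 °C) forms at the doubly activated C8a–H rather than at the neopentyl C2. It is C-methylated with MeI from the face opposite the isopropyl group.
- This comes back to the route at 15.

**Step 8, the facial selectivity at C1.** In the flat triene 15 the α-isopropyl group may oppose the catalyst. In that case the order of events is changed so that substrate control does the work.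
- The fallback sets out from 15, which is desilylated first (HF·pyridine) to the trans-fused hydroxy dione F3.
- In F3 the C8a methyl sits pseudo-axially over the β-face of the cyclopentanone, as in a 17-keto steroid.
- NaBH4 in CH2Cl2–MeOH at −78 °C reduces the saturated ketone in preference to the dienone, from the α-face, to give the 1β-hydroxy dienone F4.
- The mixed-anhydride angeloylation of step 9, applied to the only secondary hydroxyl of F4, comes back to the route at 20.

**Step 12, the 1,4-hydrogenation.** The trisubstituted diene next to a quaternary carbon may not bind chromium. In that case the two hydrogens are put in by electron transfer at the ketone stage.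
- The fallback sets out from dienone 20. SmI2 (divalent samarium, 2.5 equiv) in THF–MeOH at −78 °C reduces it in a 1,6 sense to the dienolate.
- Kinetic α-protonation of the dienolate gives the β,γ-unsaturated ketone F5.
- The Me4NBH(OAc)3 reduction of step 11, applied to F5, comes back to the route at 22.

## Further compounds

F1 | step 7 | (R)-1-diazo-3-(2,2-di-tert-butyl-4-isopropyl-7-methyl-4H-1,3,2-benzodioxasilin-4-yl)propan-2-one | [N-]=[N+]=CC(=O)C[C@@](O2)(C(C)C)c1ccc(C)cc1O[Si]2(C(C)(C)C)C(C)(C)C
F2 | step 7 | (3R)-3,4-[(di-tert-butylsilanediyl)bis(oxy)]-3-isopropyl-6-methyl-3,8a-dihydroazulen-1(2H)-one (8a-H) | O=C1C[C@@](O3)(C(C)C)C2=C(O[Si]3(C(C)(C)C)C(C)(C)C)C=C(C)C=C[C@H]21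
F3 | step 8 | (3R,3aR,8aR)-3-hydroxy-3-isopropyl-6,8a-dimethyl-2,3,3a,8a-tetrahydroazulene-1,4-dione | O=C1C[C@@](O)(C(C)C)[C@@H]2C(=O)C=C(C)C=C[C@]21C
F4 | step 8 | (1R,3R,3aR,8aR)-1,3-dihydroxy-3-isopropyl-6,8a-dimethyl-1,2,3,3a-tetrahydroazulen-4(8aH)-one | O[C@@H]1C[C@@](O)(C(C)C)[C@@H]2C(=O)C=C(C)C=C[C@]21C
F5 | step 12 | (1R,3R,3aR,8aR)-3-hydroxy-3-isopropyl-6,8a-dimethyl-4-oxo-1,2,3,3a,4,5,8,8a-octahydroazulen-1-yl (Z)-2-methylbut-2-enoate | C/C=C(/C)C(=O)O[C@@H]1C[C@@](O)(C(C)C)[C@@H]2C(=O)CC(C)=CC[C@]21C
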